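## Retrosynthetic overview

- Target 16 ⇐ bis-benzyl ether 15 ⇐ cis-2,6-oxan-4-one 14; the carbinol centre comes from axial hydride delivery.
- 14 ⇐ hydroxy enone 13 by 6-endo oxa-Michael addition. The oxane is the only ring and is closed late through a C–O bond; the aryl-bearing centre is set thermodynamically from the existing carbinol centre.
- 13 ⇐ dithiane 12 ⇐ key C3–C4 bond: lithiated styryl dithiane 8 (a cinnamoyl anion equivalent) attacks the epoxide CH2 of (R)-epichlorohydrin 7, then benzylic Grignard 11 opens the re-formed epoxide, all in one flask.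
- Dithiane 4 ⇐ enal 3 ⇐ aldehyde 1 + ylide 2; Grignard 11 ⇐ chloride 6 ⇐ alcohol 5.

Assumption: 1, 2, 5 and 7 are bought as catalogue compounds. Chain numbering runs from C1 (carbon bearing the dimethoxyphenyl ring) to C7, and the ring is C1–O–C5.

## Route

Step 1
Reactants: 1 4-(benzyloxy)-3,5-dimethoxybenzaldehyde; 2 (triphenylphosphoranylidene)acetaldehyde
Product: 3 (E)-3-[4-(benzyloxy)-3,5-dimethoxyphenyl]prop-2-enal
Conditions: 2 (1.05 equiv), PhMe, 90 °C
Reagents that add atoms: none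
Why: Wittig olefination with the stabilised formyl ylide gives the (E)-enal, and the ylide is held near one equivalent so that the more electrophilic product is not homologated further to the dienal.

Step 2
Reactants: 3 (E)-3-[4-(benzyloxy)-3,5-dimethoxyphenyl]prop-2-enal
Product: 4 2-{(E)-2-[4-(benzyloxy)-3,5-dimethoxyphenyl]ethenyl}-1,3-dithiane
Conditions: HS(CH2)3SH (1.05 equiv), I2 (5 mol%), CHCl3, rt
Reagents that add atoms: propane-1,3-dithiol, SCCCS
Why: Iodine-catalysed dithioacetalisation takes place 1,2 at the enal carbonyl without conjugate thiol addition and avoids BF3/thiol conditions that can cleave aryl benzyl ethers, installing the Corey–Seebach handle that makes C3 a latent acyl anion.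

Step 3
Reactants: 5 [4-(benzyloxy)-3-methoxyphenyl]methanol
Product: 6 1-(benzyloxy)-4-(chloromethyl)-2-methoxybenzene
Conditions: SOCl2 (1.2 equiv), CH2Cl2, 0 °C; evaporate and use at once
Reagents that add atoms: thionyl chloride, O=S(Cl)Cl
Why: Deoxychlorination of an electron-rich benzylic alcohol via its chlorosulfite is fast at 0 °C, and the labile chloride is not purified.

Step 4
Reactants: 4 2-{(E)-2-[4-(benzyloxy)-3,5-dimethoxyphenyl]ethenyl}-1,3-dithiane; 7 (R)-epichlorohydrin; 6 1-(benzyloxy)-4-(chloromethyl)-2-methoxybenzene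
Product: 12 (S)-4-[4-(benzyloxy)-3-methoxyphenyl]-1-{2-[(E)-2-(4-(benzyloxy)-3,5-dimethoxyphenyl)ethenyl]-1,3-dithian-2-yl}butan-2-ol, via lithiated dithiane 8 (not isolated), via lithium chloroalkoxide 9 (not isolated), via dithianyl epoxide 10 (not isolated), via benzylic Grignard reagent 11 (not isolated)
Conditions: n-BuLi (1.05 equiv), THF, –78 to –30 °C; 7 (1.0 equiv), –78 °C to rt; then CuI (10 mol%) and 11 (1.3 equiv, from 6 and Mg, THF, 0 °C, separate flask), –40 to 0 °C; aq NH4Cl
Reagents that add atoms: none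
Why: Corey–Seebach umpolung in a one-flask linchpin coupling: the allyl-type dithianyl anion 8 alkylates at its sulfur-bearing α-carbon on the epoxide CH2 of 7, alkoxide 9 closes to epoxide 10 without any bond to the stereocentre being broken, and Cu-catalysed SN2 opening by 11 at the new terminal CH2 gives the (S)-carbinol, so C5 is taken over unchanged from (R)-epichlorohydrin (the descriptor changes only through CIP priorities).

Step 5
Reactants: 12 (S)-4-[4-(benzyloxy)-3-methoxyphenyl]-1-{2-[(E)-2-(4-(benzyloxy)-3,5-dimethoxyphenyl)ethenyl]-1,3-dithian-2-yl}butan-2-ol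
Product: 14 (2S,6S)-2-[4-(benzyloxy)-3,5-dimethoxyphenyl]-6-{2-[4-(benzyloxy)-3-methoxyphenyl]ethyl}oxan-4-one, via hydroxy enone 13 (not isolated)
Conditions: MeI (10 equiv), CaCO3, MeCN/H2O 4:1, 45 °C; filter, concentrate; then Amberlyst-15, CH2Cl2, rt
Reagents that add atoms: water, O
Why: S-Methylation triggers alkylative hydrolysis of the dithiane to enone 13, and acid-catalysed reversible 6-endo-trig oxa-Michael addition of the C5 hydroxyl then closes the ring under thermodynamic control to the diequatorial 2,6-cis ketone, which sets the aryl-bearing centre (2S) from the existing (6S) centre.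

Step 6
Reactants: 14 (2S,6S)-2-[4-(benzyloxy)-3,5-dimethoxyphenyl]-6-{2-[4-(benzyloxy)-3-methoxyphenyl]ethyl}oxan-4-one
Product: 15 (2S,4R,6S)-2-[4-(benzyloxy)-3,5-dimethoxyphenyl]-6-{2-[4-(benzyloxy)-3-methoxyphenyl]ethyl}oxan-4-ol
Conditions: NaBH4 (1.5 equiv), MeOH/THF, –40 °C; then H2O
Reagents that add atoms: none
Why: The small hydride attacks the chair ketone with both substituents equatorial from the axial direction, giving the equatorial (4R) alcohol cis to both substituents (all-cis).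

Step 7
Reactants: 15 (2S,4R,6S)-2-[4-(benzyloxy)-3,5-dimethoxyphenyl]-6-{2-[4-(benzyloxy)-3-methoxyphenyl]ethyl}oxan-4-ol
Product: 16 (2S,4R,6S)-2-(4-hydroxy-3,5-dimethoxyphenyl)-6-[2-(4-hydroxy-3-methoxyphenyl)ethyl]oxan-4-ol
Conditions: H2 (1 atm), 10% Pd/C, EtOAc, rt; stop at full conversion
Reagents that add atoms: none
Why: Hydrogenolysis of the two aryl benzyl ethers is much faster than cleavage of the cyclic benzylic C–O bond under these mild conditions, and no stereocentre is touched.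

## Compound list

1 | 4-(benzyloxy)-3,5-dimethoxybenzaldehyde | COc1cc(C=O)cc(OC)c1OCc1ccccc1 | starting material
2 | (triphenylphosphoranylidene)acetaldehyde | O=CC=P(c1ccccc1)(c1ccccc1)c1ccccc1 | starting material
3 | (E)-3-[4-(benzyloxy)-3,5-dimethoxyphenyl]prop-2-enal | COc1cc(/C=C/C=O)cc(OC)c1OCc1ccccc1 | intermediate
4 | 2-{(E)-2-[4-(benzyloxy)-3,5-dimethoxyphenyl]ethenyl}-1,3-dithiane | COc1cc(/C=C/C2SCCCS2)cc(OC)c1OCc1ccccc1 | intermediate
5 | [4-(benzyloxy)-3-methoxyphenyl]methanol | COc1cc(CO)ccc1OCc1ccccc1 | starting material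
6 | 1-(benzyloxy)-4-(chloromethyl)-2-methoxybenzene | COc1cc(CCl)ccc1OCc1ccccc1 | intermediate
7 | (R)-epichlorohydrin, (2R)-2-(chloromethyl)oxirane | ClC[C@H]1CO1 | starting material
8 | 2-lithio-2-{(E)-2-[4-(benzyloxy)-3,5-dimethoxyphenyl]ethenyl}-1,3-dithiane | [Li]C1(/C=C/c2cc(OC)c(OCc3ccccc3)c(OC)c2)SCCCS1 | intermediate
9 | lithium (2R)-1-chloro-3-(2-{(E)-2-[4-(benzyloxy)-3,5-dimethoxyphenyl]ethenyl}-1,3-dithian-2-yl)propan-2-olate | COc1cc(/C=C/C2(C[C@H](CCl)O[Li])SCCCS2)cc(OC)c1OCc1ccccc1 | intermediate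
10 | (2R)-2-[(2-{(E)-2-[4-(benzyloxy)-3,5-dimethoxyphenyl]ethenyl}-1,3-dithian-2-yl)methyl]oxirane | COc1cc(/C=C/C2(C[C@@H]3CO3)SCCCS2)cc(OC)c1OCc1ccccc1 | intermediate
11 | [4-(benzyloxy)-3-methoxybenzyl]magnesium chloride | COc1cc(C[Mg]Cl)ccc1OCc1ccccc1 | intermediate
12 | (S)-4-[4-(benzyloxy)-3-methoxyphenyl]-1-{2-[(E)-2-(4-(benzyloxy)-3,5-dimethoxyphenyl)ethenyl]-1,3-dithian-2-yl}butan-2-ol | COc1cc(CC[C@H](O)CC2(/C=C/c3cc(OC)c(OCc4ccccc4)c(OC)c3)SCCCS2)ccc1OCc1ccccc1 | intermediate
13 | (1E,5S)-1-[4-(benzyloxy)-3,5-dimethoxyphenyl]-7-[4-(benzyloxy)-3-methoxyphenyl]-5-hydroxyhept-1-en-3-one | COc1cc(CC[C@H](O)CC(=O)/C=C/c2cc(OC)c(OCc3ccccc3)c(OC)c2)ccc1OCc1ccccc1 | intermediate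
14 | (2S,6S)-2-[4-(benzyloxy)-3,5-dimethoxyphenyl]-6-{2-[4-(benzyloxy)-3-methoxyphenyl]ethyl}oxan-4-one | COc1cc(CC[C@H]2CC(=O)C[C@@H](c3cc(OC)c(OCc4ccccc4)c(OC)c3)O2)ccc1OCc1ccccc1 | intermediate
15 | (2S,4R,6S)-2-[4-(benzyloxy)-3,5-dimethoxyphenyl]-6-{2-[4-(benzyloxy)-3-methoxyphenyl]ethyl}oxan-4-ol | COc1cc(CC[C@H]2C[C@@H](O)C[C@@H](c3cc(OC)c(OCc4ccccc4)c(OC)c3)O2)ccc1OCc1ccccc1 | intermediate
16 | (2S,4R,6S)-2-(4-hydroxy-3,5-dimethoxyphenyl)-6-[2-(4-hydroxy-3-methoxyphenyl)ethyl]oxan-4-ol | COc1cc(CC[C@H]2C[C@@H](O)C[C@@H](c3cc(OC)c(O)c(OC)c3)O2)ccc1O | target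

## Step count and risks

Total step count: 7. Longest linear sequence: 6 steps (1 → 3 → 4 → 12 → 14 → 15 → 16).

**Step 4 (three-component coupling).** The anion 8 is ambident and could react at its benzylic γ-carbon, and three reactive species share one flask. The fallback sets out from 7 and uses a non-ambident acetyl anion instead. Lithiated 2-methyl-1,3-dithiane (commercial) opens 7 and the alkoxide closes to (R)-2-[(2-methyl-1,3-dithian-2-yl)methyl]oxirane F1, which is isolated. Opening of F1 with 11 and catalytic CuI gives (S)-4-[4-(benzyloxy)-3-methoxyphenyl]-1-(2-methyl-1,3-dithian-2-yl)butan-2-ol F2. MeI/CaCO3 hydrolysis gives (4S)-6-[4-(benzyloxy)-3-methoxyphenyl]-4-hydroxyhexan-2-one F3. Pyrrolidine-mediated condensation of F3 with aldehyde 1 (enamine aldol condensation followed by oxa-Michael closure, as in the Kabbe chromanone synthesis) comes back to the route at ketone 14. The umpolung bond to the epichlorohydrin carbon is kept, and the aryl ring is attached afterwards.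

**Step 5 (dithiane hydrolysis and oxa-Michael closure).** The allylic dithiane may hydrolyse sluggishly. The free hydroxy enone 13 can dehydrate to the dienone or stay partly open, and long exposure could open the ring on the alkyl side and erode the C6 centre. The fallback sets out from 12 and closes the ring before unmasking. Catalytic TfOH in CH2Cl2 protonates the electron-rich styrene to the benzylic cation, which the C5 hydroxyl traps (intramolecular Markovnikov hydroalkoxylation, cis under reversible ionisation). This gives (8S,10S)-8-[4-(benzyloxy)-3,5-dimethoxyphenyl]-10-{2-[4-(benzyloxy)-3-methoxyphenyl]ethyl}-9-oxa-1,5-dithiaspiro[5.5]undecane F4. F4 is a simple saturated dithiane, and its MeI/CaCO3 hydrolysis comes back to the route at 14.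

**Step 7 (hydrogenolysis).** The ring C2–O bond is itself benzylic and on an electron-rich aryl group, so over-reduction to a ring-opened product is possible. The fallback sets out from 14 and removes the benzyl groups non-reductively before the reduction. BCl3 with pentamethylbenzene in CH2Cl2 at –78 °C gives (2S,6S)-2-(4-hydroxy-3,5-dimethoxyphenyl)-6-[2-(4-hydroxy-3-methoxyphenyl)ethyl]oxan-4-one F5. At the ketone stage any Lewis-acid ring opening is repaired by re-closure to the cis ketone. NaBH4 in MeOH at –40 °C then reduces F5 and comes back to the route at 16.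

## Further compounds

F1 | step 4 | (R)-2-[(2-methyl-1,3-dithian-2-yl)methyl]oxirane | CC1(C[C@@H]2CO2)SCCCS1
F2 | step 4 | (S)-4-[4-(benzyloxy)-3-methoxyphenyl]-1-(2-methyl-1,3-dithian-2-yl)butan-2-ol | COc1cc(CC[C@H](O)CC2(C)SCCCS2)ccc1OCc1ccccc1
F3 | step 4 | (4S)-6-[4-(benzyloxy)-3-methoxyphenyl]-4-hydroxyhexan-2-one | COc1cc(CC[C@H](O)CC(C)=O)ccc1OCc1ccccc1
F4 | step 5 | (8S,10S)-8-[4-(benzyloxy)-3,5-dimethoxyphenyl]-10-{2-[4-(benzyloxy)-3-methoxyphenyl]ethyl}-9-oxa-1,5-dithiaspiro[5.5]undecane | COc1cc(CC[C@H]2CC3(C[C@@H](c4cc(OC)c(OCc5ccccc5)c(OC)c4)O2)SCCCS3)ccc1OCc1ccccc1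
F5 | step 7 | (2S,6S)-2-(4-hydroxy-3,5-dimethoxyphenyl)-6-[2-(4-hydroxy-3-methoxyphenyl)ethyl]oxan-4-one | COc1cc(CC[C@H]2CC(=O)C[C@@H](c3cc(OC)c(O)c(OC)c3)O2)ccc1O
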